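## Structural features

The target is a germacranolide: a ten-membered carbocycle (C1–C10) trans-fused at C6–C7 to a γ-lactone (C6–O–C12(=O)–C11–C7), with a Z-trisubstituted C1=C10 olefin and an E-trisubstituted C4=C5 olefin, each bearing a methyl group. It has five stereocentres, (2S,6R,7R,8R,11S) in germacrane numbering. C6, C7 and C8 are contiguous (H-6/H-7 trans, H-7/H-8 cis, so the O8 acetate is β); quaternary C11 adjoins C7 with its hydroxyl on the face of H-7 and its CH2Cl group on the face of C8; C2 (α-OH) lies isolated between the two olefins. The tertiary chlorohydrin closes to a spiro-epoxide with base, the lactone can migrate to a free O8, and the acetate, the allylic C2 alcohol and the acid-sensitive 1(10),4-diene narrow the pH window of the late steps. The real difficulties are the Z geometry of a trisubstituted olefin inside a medium ring, closure of the ten-membered ring with control of C6 and C7, and telling O8 (acetylated) from O2 (free). The key step exploits the 1,5-relationship O8–C8–C9–C10=C1–C2–O2: one silicon atom bridging the two oxygens puts C1=C10 in an eight-membered 1,3-dioxa-2-silacyclooct-5-ene, which can only hold the Z isomer. On that silaketal ring the C7 and C3 chains are trans, which matters for the later carbocycle closure.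

## Logic of the disconnections

Cutting the O8–acetyl bond of 29 leads through 28 and 27 to 26. Acetylation is placed last because a free O8 is the group most able to disturb the lactone, and an acetate would not survive the enolate chemistry. The forward demand is that O2 be masked selectively in 26 before O8 is acylated.

Cutting the C13–Cl bond of 26 and restoring the O8–Si–O2 bridge leads through 25 to 24. A spiro-epoxide carries the C11 oxygen with its configuration and leaves only a methylene carbon for chloride to attack. The forward demand is attack at C13 only, under non-basic conditions, and silicon removal without fluoride opening the epoxide (hence chloride first).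

Cutting the C11–O and C13–O bonds of 24 leads to 23. The exocyclic olefin is the only electron-poor one, so a nucleophilic oxidant can select it. The forward demand is oxygen delivery to the face of H-7.

Cutting C11=C13 of 23 leads through 22 and 21 to 20. C13 is absent from the metathesis skeleton and must be added after the lactone exists. The forward demand is clean enolisation of a lactone with no free hydroxyl, which is why the silicon bridge is kept to this point.

Cutting C6–C7 and the O6–C12 ester bond of 20 leads through 19 to 18. This opens the carbocycle and the lactone together and returns an acyclic aldehyde–enoate pair. The forward demand is a ten-membered closure across the silaketal that sets C6 and C7.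

Cutting C1=C10 of 18 leads to 17; this is the key disconnection. It removes the eight-membered ring and the only geometrically difficult olefin. The forward demand is ring closure onto a 1,1-disubstituted olefin in the presence of two conjugated olefins. C6 is carried at the aldehyde level rather than as a protected alcohol, so that 18 is directly the cyclisation substrate.

Cutting the two Si–O bonds of 17 leads to 4, 14 and 15. This divides the molecule into a C7–C12 piece and a C1–C6 piece, each with one stereocentre. The forward demand is stepwise silylation so that only the mixed silaketal forms.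

Cutting C8–C9 of 4 leads to 1 and 2. The forward demand is reagent-controlled 2-methylallyl transfer to the Re face of the aldehyde without touching the enoate.

Cutting back the C6 oxidation level, the C5–C6 bond and the C4–methyl bond of 14 leads through 13 and 12 to 11. An allyl or 2-methylallyl transfer to acrolein cannot supply C3–C6 with its E-trisubstituted olefin, so the olefin is made by syn-carbometalation of a terminal alkyne. The forward demand is that the vinyl group and the free hydroxyl of 11 tolerate the organoaluminium chemistry and that only the primary alcohol of 13 is oxidised.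

Cutting the terminal vinyl carbon and the C3–C4 bond of 11 leads through 10, 9 and 8 to 5 and 6. C2 is taken from the chiral pool, which fixes its configuration without relying on an asymmetric addition to acrolein. The forward demand is epoxide opening at the unsubstituted carbon only.

## Other disconnections considered

Alternative 1: The cut is transannular. A C5–C10 bond is added in the retron so that C10, C1, C2, C3, C4 and C5 form a cyclohexa-1,3-diene cis-fused to a six-membered ring holding C6–C9. The forward key step would be a light-driven conrotatory six-electron ring opening that breaks C5–C10 and releases triene A1.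
- In its favour: the ten-membered ring is unveiled from a six–six system without high dilution, and C6, C7 and C8 can be set on a rigid bicycle.
- Against it here: conrotatory opening of a cis-fused diene gives one E and one Z terminal olefin, but nothing dictates which end becomes Z. The triene can re-close or undergo 1,7-hydrogen shifts. A1 still needs enol ether hydrolysis and stereoselective reduction at C2, oxidation of C12 to the carboxyl level, lactonisation onto O6, and the C11/C13 chemistry.
- Comparison: on structure, A1 already holds all fifteen carbons, C13 included, which 18 does not; there the alternative is the better. On ring formation as such, a unimolecular pericyclic step is the equal or the better of the separate ten-membered closure of step 8. On olefin geometry the chosen plan is stronger, because ring size and not torquoselectivity fixes Z. On step economy after the key step the chosen plan should be shorter.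
- A point of notation: the C2=C3 bond of A1 has the ring carbons cis, which is E by the sequence rule because oxygen outranks C1.

Alternative 2: The cut is C7–C11, with a temporary C8–C11 bond. In the forward sense a rhodium carbenoid generated with Rh2(OAc)4 at C11 of an O6 diazoacetate arm adds to an (E) C7=C8 silyl enol ether and gives cyclopropane-fused lactone A2. Strain-release opening of the C8–C11 bond would then leave the lactone with a C8 aldehyde on C7.
- In its favour: intramolecular delivery sets C7 relative to C6 through a cis-fused bicycle, and the lactone is in place early. On the predictability of the C6/C7 relationship this alternative is the better of the two plans.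
- Against it here: the same O6 arm is also allylic to C4=C5, so cyclopropanation of that olefin competes and chemoselectivity rests only on the higher nucleophilicity of the enol ether. C8 becomes trigonal on ring opening and must be set again. The ten-membered ring and the Z C1=C10 olefin remain to be made, for instance by metathesis onto the C1 vinyl group of A2, where a ten-membered ring does not enforce Z. C13 is missing, as in the chosen plan (equal on this point).
- Comparison: mechanistically the carbenoid step is well understood, but it solves the part of the structure that is less difficult; the chosen plan solves the Z olefin outright and leaves C6/C7 to a less certain step. Step economy should favour the chosen plan.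

Alternative 3: The cut is C8–C9. In the forward sense a C8 aldehyde on C7 of the preformed lactone reacts with a pinacol boronate at C1 of the same molecule (C9H2=C10(Me)–C1H(Bpin)) through a six-membered chair. This forms C8–C9, moves the olefin to C1=C10 and closes the ten-membered ring to give A3.
- In its favour: one step makes the ring, the Z olefin (the C2-bearing α-substituent prefers the pseudo-axial position, away from the pinacol methyls) and the C8 stereocentre by chirality transfer. A3 emerges with O8 free and O2 silylated, so the O2/O8 problem does not arise; on this and on overall step economy the alternative is the better plan.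
- Against it here: a configurationally defined secondary allylic boronate next to the C2 stereocentre must be made and kept while an aldehyde is unveiled in the same molecule. Intermolecular allylboration competes with a strained ten-membered bicyclic transition state. Z selectivity is a conformational preference that ring strain may override.
- Comparison: C8 is set with comparable reliability in both plans (chair allylboration in each). The Z geometry is better guaranteed in the chosen plan. Both lack C13 at the key stage and need the same late methylenation (equal).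

Key step: step 7

Remark on the chemistry: locants follow germacrane numbering, and α means the face of the ten-membered ring that carries H-7. C6 is carried through the metathesis as the aldehyde, a spectator-group choice that leaves the skeleton of 17 and 18 unchanged.

## Route

Step 1
Reactants: 1 methyl (2E)-4-oxobut-2-enoate; 2 2-methylallylmagnesium chloride
Product: 4 methyl (2E,4R)-4-hydroxy-6-methylhepta-2,6-dienoate, via B-(2-methylallyl)diisopinocampheylborane 3 (not isolated)
Conditions: (+)-Ipc2BOMe, 2, Et2O, 0 °C to rt; then 1, −78 °C; then HOCH2CH2NH2, rt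
Reagents that add atoms: none
Why: Brown-type asymmetric allylboration through a six-membered chair; the reagent from (+)-Ipc2BOMe should deliver the 2-methylallyl group to the Re face of the aldehyde and set C8 as R. The enoate is inert at −78 °C, and the amino alcohol work-up avoids basic peroxide.

Step 2
Reactants: 5 ethynyltrimethylsilane; 6 (S)-epichlorohydrin
Product: 8 (2S)-1-chloro-5-(trimethylsilyl)pent-4-yn-2-ol, via lithium (trimethylsilyl)acetylide 7 (not isolated)
Conditions: n-BuLi, THF, −78 °C; BF3·OEt2; then 6, −78 °C
Reagents that add atoms: none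
Why: BF3-assisted opening of the epoxide by the lithium acetylide occurs at the unsubstituted carbon at −78 °C; no bond to the stereocentre (the future C2) is made or broken.

Step 3
Reactants: 8 (2S)-1-chloro-5-(trimethylsilyl)pent-4-yn-2-ol
Product: 11 (3S)-hex-1-en-5-yn-3-ol, via silyl alkynyl epoxide 9 (not isolated), via (3S)-6-(trimethylsilyl)hex-1-en-5-yn-3-ol 10 (not isolated)
Conditions: Me3S+ I− (3.5 equiv), n-BuLi (3.4 equiv), THF, −20 °C to rt; then MeOH, K2CO3 (cat.), rt
Reagents that add atoms: trimethylsulfonium iodide, C[S+](C)C.[I-]
Why: Excess dimethylsulfonium methylide closes the chlorohydrin to the terminal epoxide, opens it at CH2 and eliminates dimethyl sulfide to give the one-carbon-homologated allylic alcohol (Corey–Chaykovsky-type homologation). The carbinol keeps its configuration, and methoxide formed on adding methanol removes the alkynyl silyl group.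

Step 4
Reactants: 11 (3S)-hex-1-en-5-yn-3-ol
Product: 13 (2E,5S)-3-methylhepta-2,6-diene-1,5-diol, via alkenylalane 12 (not isolated)
Conditions: AlMe3 (3 equiv), Cp2ZrCl2 (0.25 equiv), CH2Cl2, 0 °C to rt; then n-BuLi, THF, −78 °C; (CH2O)n, −78 °C to rt
Reagents that add atoms: trimethylaluminium, C[Al](C)C; formaldehyde (as paraformaldehyde), C=O
Why: Negishi zirconium-catalysed syn-carboalumination puts the methyl on the internal alkyne carbon and aluminium on the terminus, fixing the E C4=C5 geometry. The alkenylalanate formed with n-BuLi is hydroxymethylated with retention, and the monosubstituted vinyl group does not react under these conditions.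

Step 5
Reactants: 13 (2E,5S)-3-methylhepta-2,6-diene-1,5-diol
Product: 14 (2E,5S)-5-hydroxy-3-methylhepta-2,6-dienal
Conditions: TEMPO (0.1 equiv), PhI(OAc)2 (1.1 equiv), CH2Cl2, rt
Reagents that add atoms: none
Why: Oxoammonium oxidation is selective for the primary allylic alcohol over the secondary one, so O2 stays free for silylation and C6 reaches the aldehyde level without a protecting group.

Step 6
Reactants: 4 methyl (2E,4R)-4-hydroxy-6-methylhepta-2,6-dienoate; 15 dichlorodi(propan-2-yl)silane; 14 (2E,5S)-5-hydroxy-3-methylhepta-2,6-dienal
Product: 17 methyl (2E,4R)-6-methyl-4-{[{[(3S,5E)-5-methyl-7-oxohepta-1,5-dien-3-yl]oxy}di(propan-2-yl)silyl]oxy}hepta-2,6-dienoate, via monochlorosilane 16 (not isolated)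
Conditions: 15 (3 equiv), imidazole, CH2Cl2, 0 °C; excess 15 removed in vacuo; then 14, imidazole, DMF, 0 °C to rt
Reagents that add atoms: none
Why: Sequential silylation: with excess 15 the first alcohol stops at the monochlorosilane, whose remaining Si–Cl bond is then displaced by the second alcohol. This order fixes which two alcohols are joined, and no stereocentre is involved.

Step 7
Reactants: 17 methyl (2E,4R)-6-methyl-4-{[{[(3S,5E)-5-methyl-7-oxohepta-1,5-dien-3-yl]oxy}di(propan-2-yl)silyl]oxy}hepta-2,6-dienoate
Product: 18 methyl (2E)-3-{(4S,5Z,8R)-6-methyl-4-[(2E)-2-methyl-4-oxobut-2-en-1-yl]-2,2-di(propan-2-yl)-1,3-dioxa-2-silacyclooct-5-en-8-yl}prop-2-enoate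
Conditions: second-generation Grubbs catalyst RuCl2(=CHPh)(H2IMes)(PCy3) (10 mol %), 1,4-benzoquinone (20 mol %), toluene (2 mM), 80 °C, argon sparge
Reagents that add atoms: none
Why: Ring-closing olefin metathesis by the Chauvin mechanism: the ruthenium benzylidene exchanges onto the monosubstituted C1 vinyl group, the new alkylidene adds across the tethered 1,1-disubstituted C10 olefin to a ruthenacyclobutane, and cycloreversion forms C1=C10 and a ruthenium methylidene that turns over with loss of ethylene. The closest known reaction type is the temporary-silicon-tethered ring-closing metathesis of unsymmetrical bis-alkoxysilanes to seven- and eight-membered silaketals containing Z-trisubstituted olefins. One ring is closed, the eight-membered 1,3-dioxa-2-silacyclooct-5-ene (C8, C9, C10, C1, C2, O, Si, O), by intramolecular metathesis in which both olefinic carbons become ring members. No stereocentre is formed; C8 and C2 are spectators and end up trans on the new ring. The step needs Z geometry, which the ring size secures because an E-trisubstituted olefin in an eight-membered ring would be prohibitively strained. It needs C1/C10 cross-coupling in place of homo-coupling, which the tether secures at high dilution with removal of ethylene. It needs the conjugated olefins to stay out: the trisubstituted enal olefin is inert, closure onto C7 of the enoate would have to expel an ester-substituted ruthenium carbene, and benzoquinone suppresses hydride-mediated olefin migration.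

Step 8
Reactants: 18 methyl (2E)-3-{(4S,5Z,8R)-6-methyl-4-[(2E)-2-methyl-4-oxobut-2-en-1-yl]-2,2-di(propan-2-yl)-1,3-dioxa-2-silacyclooct-5-en-8-yl}prop-2-enoate
Product: 20 2α,8β-O-[di(propan-2-yl)silanediyl]-2α,8β-dihydroxy-13-norgermacra-1(10)Z,4E-dien-12,6α-olide (H-6β, H-7α), via ring-closed hydroxy ester 19 (not isolated)
Conditions: SmI2 (3 equiv), t-BuOH (3 equiv), THF, slow addition of 18 to 2 mM, −78 to −20 °C
Reagents that add atoms: none
Why: Proposed new method: divalent samarium reduces the enal to a C6 ketyl that adds to C7 of the enoate in a 10-exo-trig closure, the samarium enolate is protonated and the C6 alkoxide expels methoxide to close the γ-lactone; the closest known reaction type is the SmI2 ketyl–enoate cyclisation with lactonisation used for five- to eight-membered rings, together with SmI2 Barbier and Reformatsky macrocyclisations. C7 should be set by the silaketal, which lets C6 approach only anti to H-8 and onto the enoate face left open when the C8–O bond lies in the enoate plane (the other rotamer puts the OSi(iPr)2 group on the attacked face); C6 should follow from the usual anti arrangement of the samarium-bound oxygen and C7=C11, which corresponds to the trans-fused lactone.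

Step 9
Reactants: 20 2α,8β-O-[di(propan-2-yl)silanediyl]-2α,8β-dihydroxy-13-norgermacra-1(10)Z,4E-dien-12,6α-olide
Product: 21 13-(dimethylamino)-2α,8β-O-[di(propan-2-yl)silanediyl]-2α,8β-dihydroxy-11,13-dihydrogermacra-1(10)Z,4E-dien-12,6α-olide
Conditions: LiN(iPr)2 (1.2 equiv), THF, −78 °C; CH2=NMe2+ I−, −78 °C to rt
Reagents that add atoms: N,N-dimethylmethyleneiminium iodide (Eschenmoser's salt), C=[N+](C)C.[I-]
Why: The lactone α-CH2 is the only acidic site and carries no β-leaving group, so its lithium enolate undergoes a clean Mannich reaction. The C11 configuration (aminomethyl expected anti to C8) is immaterial because it is erased in step 10.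

Step 10
Reactants: 21 13-(dimethylamino)-2α,8β-O-[di(propan-2-yl)silanediyl]-2α,8β-dihydroxy-11,13-dihydrogermacra-1(10)Z,4E-dien-12,6α-olide
Product: 23 2α,8β-O-[di(propan-2-yl)silanediyl]-2α,8β-dihydroxygermacra-1(10)Z,4E,11(13)-trien-12,6α-olide, via trimethylammonium iodide 22 (not isolated)
Conditions: MeI, MeOH, rt; then NaHCO3 (aq), CH2Cl2, rt
Reagents that add atoms: none
Why: Exhaustive N-methylation followed by mild-base elimination of trimethylamine (Hofmann-type, E1cB through the lactone enolate) gives the exocyclic methylene; this is the standard α-methylenation of γ-lactones.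

Step 11
Reactants: 23 2α,8β-O-[di(propan-2-yl)silanediyl]-2α,8β-dihydroxygermacra-1(10)Z,4E,11(13)-trien-12,6α-olide
Product: 24 11α,13-epoxy-2α,8β-O-[di(propan-2-yl)silanediyl]-2α,8β-dihydroxygermacra-1(10)Z,4E-dien-12,6α-olide
Conditions: t-BuOOH (1.5 equiv), n-BuLi (1.0 equiv), THF, −78 to −20 °C
Reagents that add atoms: tert-butyl hydroperoxide, CC(C)(C)OO
Why: Weitz–Scheffer-type nucleophilic epoxidation: the peroxide anion adds only to the conjugate acceptor at C13 and leaves both electron-rich trisubstituted olefins. The enolate should close onto oxygen from the face of H-7, anti to the C7–C8 bond, placing the C11 oxygen α (11R).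

Step 12
Reactants: 24 11α,13-epoxy-2α,8β-O-[di(propan-2-yl)silanediyl]-2α,8β-dihydroxygermacra-1(10)Z,4E-dien-12,6α-olide
Product: 26 13-chloro-2α,8β,11α-trihydroxygermacra-1(10)Z,4E-dien-12,6α-olide, via silaketal chlorohydrin 25 (not isolated)
Conditions: LiCl (10 equiv), AcOH (5 equiv), THF, rt; then HF·pyridine, pyridine, 0 °C to rt
Reagents that add atoms: lithium chloride, [Li+].[Cl-]
Why: Chloride opens the acid-activated spiro-epoxide by SN2 attack at the C13 methylene (C11 is fully substituted and deactivated by the carbonyl), so the C11–O bond and its configuration are kept. Fluoride then cleaves both Si–O bonds, and the acidic medium keeps the chlorohydrin from reverting to the epoxide.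

Step 13
Reactants: 26 13-chloro-2α,8β,11α-trihydroxygermacra-1(10)Z,4E-dien-12,6α-olide
Product: 27 2α-(tert-butyldimethylsilyloxy)-13-chloro-8β,11α-dihydroxygermacra-1(10)Z,4E-dien-12,6α-olide
Conditions: TBSCl (1.2 equiv), imidazole, DMF, −20 to 0 °C
Reagents that add atoms: tert-butyldimethylsilyl chloride, CC(C)(C)[Si](C)(C)Cl
Why: The three hydroxyls differ sterically: O2 is a secondary allylic alcohol between CH and CH2, O8 is flanked by the branched C7 and the lactone, and O11 is tertiary, so the bulky silyl chloride should go to O2. Imidazole is too weak a base to close the chlorohydrin.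

Step 14
Reactants: 27 2α-(tert-butyldimethylsilyloxy)-13-chloro-8β,11α-dihydroxygermacra-1(10)Z,4E-dien-12,6α-olide
Product: 29 8β-acetoxy-13-chloro-2α,11α-dihydroxygermacra-1(10)Z,4E-dien-12,6α-olide (CNP0360028.4), via silyl ether acetate 28 (not isolated)
Conditions: Ac2O, pyridine, DMAP (cat.), CH2Cl2, 0 °C; MeOH quench; then HF·pyridine, THF, 0 °C to rt
Reagents that add atoms: acetic anhydride, CC(=O)OC(C)=O
Why: DMAP-catalysed acetylation takes the remaining secondary alcohol O8 while the tertiary O11 stays free at 0 °C. Buffered HF then removes the silyl ether under non-basic conditions, so acyl migration, lactone transposition and epoxide formation are not expected.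

## Compound list

1 | methyl (2E)-4-oxobut-2-enoate | COC(=O)/C=C/C=O | starting material
2 | 2-methylallylmagnesium chloride | CC(=C)C[Mg]Cl | starting material
3 | B-(2-methylallyl)diisopinocampheylborane (from (+)-Ipc2BOMe, (−)-α-pinene series) | CC(=C)CB([C@H]1C[C@H]2C[C@@H]([C@@H]1C)C2(C)C)[C@H]1C[C@H]2C[C@@H]([C@@H]1C)C2(C)C | intermediate
4 | methyl (2E,4R)-4-hydroxy-6-methylhepta-2,6-dienoate | COC(=O)/C=C/[C@H](O)CC(C)=C | intermediate
5 | ethynyltrimethylsilane | C#C[Si](C)(C)C | starting material
6 | (S)-epichlorohydrin, (2S)-2-(chloromethyl)oxirane | ClC[C@@H]1CO1 | starting material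
7 | lithium (trimethylsilyl)acetylide | [Li]C#C[Si](C)(C)C | intermediate
8 | (2S)-1-chloro-5-(trimethylsilyl)pent-4-yn-2-ol | ClC[C@@H](O)CC#C[Si](C)(C)C | intermediate
9 | trimethyl{3-[(2S)-oxiran-2-yl]prop-1-yn-1-yl}silane | C[Si](C)(C)C#CC[C@H]1CO1 | intermediate
10 | (3S)-6-(trimethylsilyl)hex-1-en-5-yn-3-ol | C=C[C@@H](O)CC#C[Si](C)(C)C | intermediate
11 | (3S)-hex-1-en-5-yn-3-ol | C=C[C@@H](O)CC#C | intermediate
12 | dimethylaluminium (3S,5E)-6-(dimethylalumanyl)-5-methylhexa-1,5-dien-3-olate | C=C[C@H](C/C(C)=C/[Al](C)C)O[Al](C)C | intermediate
13 | (2E,5S)-3-methylhepta-2,6-diene-1,5-diol | OC/C=C(C)/C[C@H](O)C=C | intermediate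
14 | (2E,5S)-5-hydroxy-3-methylhepta-2,6-dienal | O=C/C=C(C)/C[C@H](O)C=C | intermediate
15 | dichlorodi(propan-2-yl)silane | CC(C)[Si](Cl)(Cl)C(C)C | starting material
16 | methyl (2E,4R)-4-{[chlorodi(propan-2-yl)silyl]oxy}-6-methylhepta-2,6-dienoate | COC(=O)/C=C/[C@@H](CC(C)=C)O[Si](Cl)(C(C)C)C(C)C | intermediate
17 | methyl (2E,4R)-6-methyl-4-{[{[(3S,5E)-5-methyl-7-oxohepta-1,5-dien-3-yl]oxy}di(propan-2-yl)silyl]oxy}hepta-2,6-dienoate | COC(=O)/C=C/[C@@H](CC(C)=C)O[Si](C(C)C)(C(C)C)O[C@H](C=C)C/C(C)=C/C=O | intermediate
18 | methyl (2E)-3-{(4S,5Z,8R)-6-methyl-4-[(2E)-2-methyl-4-oxobut-2-en-1-yl]-2,2-di(propan-2-yl)-1,3-dioxa-2-silacyclooct-5-en-8-yl}prop-2-enoate | COC(=O)/C=C/[C@H]1C/C(C)=C\[C@H](C/C(C)=C/C=O)O[Si](C(C)C)(C(C)C)O1 | intermediate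
19 | methyl 2α,8β-O-[di(propan-2-yl)silanediyl]-2α,6α,8β-trihydroxy-13-norgermacra-1(10)Z,4E-dien-12-oate (H-6β, H-7α; formed as its samarium alkoxide) | CC(C)[Si]4(C(C)C)O[C@@H]1C/C(C)=C\[C@@H](O4)C/C(C)=C/[C@@H](O)[C@@H]1CC(=O)OC | intermediate
20 | 2α,8β-O-[di(propan-2-yl)silanediyl]-2α,8β-dihydroxy-13-norgermacra-1(10)Z,4E-dien-12,6α-olide (H-6β, H-7α) | CC(C)[Si]4(C(C)C)O[C@@H]1C/C(C)=C\[C@@H](O4)C/C(C)=C/[C@H]2OC(=O)C[C@@H]21 | intermediate
21 | 13-(dimethylamino)-2α,8β-O-[di(propan-2-yl)silanediyl]-2α,8β-dihydroxy-11,13-dihydrogermacra-1(10)Z,4E-dien-12,6α-olide (aminomethyl group drawn α) | CC(C)[Si]4(C(C)C)O[C@@H]1C/C(C)=C\[C@@H](O4)C/C(C)=C/[C@H]2OC(=O)[C@@H](CN(C)C)[C@@H]21 | intermediate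
22 | N-methyl quaternary ammonium iodide of 21 | CC(C)[Si]4(C(C)C)O[C@@H]1C/C(C)=C\[C@@H](O4)C/C(C)=C/[C@H]2OC(=O)[C@@H](C[N+](C)(C)C)[C@@H]21.[I-] | intermediate
23 | 2α,8β-O-[di(propan-2-yl)silanediyl]-2α,8β-dihydroxygermacra-1(10)Z,4E,11(13)-trien-12,6α-olide | CC(C)[Si]4(C(C)C)O[C@@H]1C/C(C)=C\[C@@H](O4)C/C(C)=C/[C@H]2OC(=O)C(=C)[C@@H]21 | intermediate
24 | 11α,13-epoxy-2α,8β-O-[di(propan-2-yl)silanediyl]-2α,8β-dihydroxygermacra-1(10)Z,4E-dien-12,6α-olide | CC(C)[Si]4(C(C)C)O[C@@H]1C/C(C)=C\[C@@H](O4)C/C(C)=C/[C@H]2OC(=O)[C@]3(CO3)[C@@H]21 | intermediate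
25 | 13-chloro-2α,8β-O-[di(propan-2-yl)silanediyl]-2α,8β,11α-trihydroxygermacra-1(10)Z,4E-dien-12,6α-olide | CC(C)[Si]4(C(C)C)O[C@@H]1C/C(C)=C\[C@@H](O4)C/C(C)=C/[C@H]2OC(=O)[C@](O)(CCl)[C@@H]21 | intermediate
26 | 13-chloro-2α,8β,11α-trihydroxygermacra-1(10)Z,4E-dien-12,6α-olide | O[C@@H]1C/C(C)=C\[C@@H](O)C/C(C)=C/[C@H]2OC(=O)[C@](O)(CCl)[C@@H]21 | intermediate
27 | 2α-(tert-butyldimethylsilyloxy)-13-chloro-8β,11α-dihydroxygermacra-1(10)Z,4E-dien-12,6α-olide | O[C@@H]1C/C(C)=C\[C@@H](O[Si](C)(C)C(C)(C)C)C/C(C)=C/[C@H]2OC(=O)[C@](O)(CCl)[C@@H]21 | intermediate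
28 | 8β-acetoxy-2α-(tert-butyldimethylsilyloxy)-13-chloro-11α-hydroxygermacra-1(10)Z,4E-dien-12,6α-olide | CC(=O)O[C@@H]1C/C(C)=C\[C@@H](O[Si](C)(C)C(C)(C)C)C/C(C)=C/[C@H]2OC(=O)[C@](O)(CCl)[C@@H]21 | intermediate
29 | 8β-acetoxy-13-chloro-2α,11α-dihydroxygermacra-1(10)Z,4E-dien-12,6α-olide, (2S,6R,7R,8R,11S), CNP0360028.4 | CC(=O)O[C@@H]1C/C(C)=C\[C@@H](O)C/C(C)=C/[C@H]2OC(=O)[C@](O)(CCl)[C@@H]21 | target

## Step count and least certain steps

Total: 14 steps. Longest linear sequence: 13 steps (steps 2 to 14, from 5 and 6).

Step 8 (carries the label). Most likely to go wrong: the ketyl is consumed before it reaches C7, by over-reduction to the allylic alcohol, by pinacol-type dimerisation, or by bonding through the γ-carbon C4 of the delocalised radical in an eight-membered closure. The reason is that a 10-exo radical cyclisation is slow and here has to close across a silaketal on which the two reacting chains are trans, giving an in,out-bridged bicycle. Facial selectivity at C7 and C6 rests on conformational arguments only, so epimer formation is the second hazard. The fallback replaces the radical closure by the intramolecular chromium-mediated allylation of the Barbier kind that is established for germacranolide rings, and it brings C13 in before the ring is closed. It sets out from 18.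
- Luche reduction (NaBH4, CeCl3·7H2O, MeOH, −78 °C) of the aldehyde gives allylic alcohol F1.
- 4-Methoxybenzyl 2,2,2-trichloroacetimidate with catalytic camphorsulfonic acid gives ether F2.
- Conjugate addition of PhSeLi to the enoate and trapping of the ester enolate with gaseous formaldehyde gives selenide F3 as a mixture at C7 and C11.
- H2O2/pyridine at 0 °C triggers selenoxide syn-elimination and returns the olefin as 2-(hydroxymethyl)enoate F4.
- CBr4/PPh3 gives allylic bromide F5.
- DDQ (2.5 equiv) in wet CH2Cl2 removes the 4-methoxybenzyl group and oxidises the freed allylic alcohol to bromo enal F6.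
- CrCl2 (divalent chromium, excess, THF/DMF, high dilution) forms the allylchromium species, which attacks the C6 aldehyde through its γ-carbon C7 in a six-membered Zimmerman–Traxler array; the C6 alkoxide lactonises onto the ester.

This rejoins the route at 23, so steps 9 and 10 are not needed.

Step 7 (key step). Most likely to go wrong: closure onto the 1,1-disubstituted olefin is the slowest metathesis event available to the C1 alkylidene. Intermolecular cross-metathesis at the vinyl group (oligomerisation), hydride-induced olefin migration and, less probably, engagement of the conjugated ester olefin next to C8 can therefore take over. The fallback takes the conjugated ester out of the metathesis substrate and builds it afterwards. It sets out from 2, 14 and 15.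
- 2-[(4-Methoxybenzyl)oxy]acetaldehyde is 2-methylallylated with the reagent of step 1 (made from 2) to give alcohol F7.
- Silylation as in step 6, first F7 with 15 and then 14, gives bis-alkoxysilane F8.
- The same ring-closing metathesis gives silaketal F9.
- DDQ in CH2Cl2/pH 7 buffer frees primary alcohol F10.
- Dess–Martin periodinane gives aldehyde F11.
- Wittig olefination with Ph3P=CHCO2Me (1.05 equiv, CH2Cl2, 0 °C) reacts at the α-silyloxy aldehyde in preference to the hindered conjugated aldehyde and installs the E-enoate.

This rejoins the route at 18.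

Step 13. Most likely to go wrong: silylation at O8 in place of or in addition to O2, because the discrimination is steric only. The mildly basic medium could also start migration of the lactone to the free O8. The fallback drops the protecting group and differentiates the two esters enzymatically. It sets out from 26: acetylation of both secondary alcohols (Ac2O, pyridine, DMAP, 0 °C) gives diacetate F12, and a lipase (Candida antarctica lipase B, pH 7 phosphate buffer/acetone, rt) hydrolyses the exposed allylic C2 acetate under neutral conditions that leave the chlorohydrin and the lactone alone. This rejoins the route at 29.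

## Further compounds

F1 | step 8 | methyl (2E)-3-{(4S,5Z,8R)-4-[(2E)-4-hydroxy-2-methylbut-2-en-1-yl]-6-methyl-2,2-di(propan-2-yl)-1,3-dioxa-2-silacyclooct-5-en-8-yl}prop-2-enoate | COC(=O)/C=C/[C@H]1C/C(C)=C\[C@H](C/C(C)=C/CO)O[Si](C(C)C)(C(C)C)O1
F2 | step 8 | methyl (2E)-3-{(4S,5Z,8R)-4-[(2E)-4-[(4-methoxybenzyl)oxy]-2-methylbut-2-en-1-yl]-6-methyl-2,2-di(propan-2-yl)-1,3-dioxa-2-silacyclooct-5-en-8-yl}prop-2-enoate | COC(=O)/C=C/[C@H]1C/C(C)=C\[C@H](C/C(C)=C/COCc2ccc(OC)cc2)O[Si](C(C)C)(C(C)C)O1
F3 | step 8 | methyl 2-(hydroxymethyl)-3-(phenylselanyl)-3-{(4S,5Z,8R)-4-[(2E)-4-[(4-methoxybenzyl)oxy]-2-methylbut-2-en-1-yl]-6-methyl-2,2-di(propan-2-yl)-1,3-dioxa-2-silacyclooct-5-en-8-yl}propanoate (mixture at C2 and C3 of the propanoate) | COC(=O)C(CO)C([Se]c3ccccc3)[C@H]1C/C(C)=C\[C@H](C/C(C)=C/COCc2ccc(OC)cc2)O[Si](C(C)C)(C(C)C)O1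
F4 | step 8 | methyl (2E)-2-(hydroxymethyl)-3-{(4S,5Z,8R)-4-[(2E)-4-[(4-methoxybenzyl)oxy]-2-methylbut-2-en-1-yl]-6-methyl-2,2-di(propan-2-yl)-1,3-dioxa-2-silacyclooct-5-en-8-yl}prop-2-enoate | COC(=O)/C(CO)=C/[C@H]1C/C(C)=C\[C@H](C/C(C)=C/COCc2ccc(OC)cc2)O[Si](C(C)C)(C(C)C)O1
F5 | step 8 | methyl (2Z)-2-(bromomethyl)-3-{(4S,5Z,8R)-4-[(2E)-4-[(4-methoxybenzyl)oxy]-2-methylbut-2-en-1-yl]-6-methyl-2,2-di(propan-2-yl)-1,3-dioxa-2-silacyclooct-5-en-8-yl}prop-2-enoate | COC(=O)/C(CBr)=C/[C@H]1C/C(C)=C\[C@H](C/C(C)=C/COCc2ccc(OC)cc2)O[Si](C(C)C)(C(C)C)O1
F6 | step 8 | methyl (2Z)-2-(bromomethyl)-3-{(4S,5Z,8R)-6-methyl-4-[(2E)-2-methyl-4-oxobut-2-en-1-yl]-2,2-di(propan-2-yl)-1,3-dioxa-2-silacyclooct-5-en-8-yl}prop-2-enoate | COC(=O)/C(CBr)=C/[C@H]1C/C(C)=C\[C@H](C/C(C)=C/C=O)O[Si](C(C)C)(C(C)C)O1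
F7 | step 7 | (2R)-1-[(4-methoxybenzyl)oxy]-4-methylpent-4-en-2-ol | COc1ccc(COC[C@H](O)CC(C)=C)cc1
F8 | step 7 | (2E,5S)-5-{[{[(2R)-1-[(4-methoxybenzyl)oxy]-4-methylpent-4-en-2-yl]oxy}di(propan-2-yl)silyl]oxy}-3-methylhepta-2,6-dienal | COc1ccc(COC[C@@H](CC(C)=C)O[Si](C(C)C)(C(C)C)O[C@H](C=C)C/C(C)=C/C=O)cc1
F9 | step 7 | (2E)-4-{(4S,5Z,8R)-8-{[(4-methoxybenzyl)oxy]methyl}-6-methyl-2,2-di(propan-2-yl)-1,3-dioxa-2-silacyclooct-5-en-4-yl}-3-methylbut-2-enal | COc1ccc(COC[C@H]2C/C(C)=C\[C@H](C/C(C)=C/C=O)O[Si](C(C)C)(C(C)C)O2)cc1
F10 | step 7 | (2E)-4-[(4S,5Z,8R)-8-(hydroxymethyl)-6-methyl-2,2-di(propan-2-yl)-1,3-dioxa-2-silacyclooct-5-en-4-yl]-3-methylbut-2-enal | OC[C@H]1C/C(C)=C\[C@H](C/C(C)=C/C=O)O[Si](C(C)C)(C(C)C)O1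
F11 | step 7 | (4S,5Z,8R)-6-methyl-4-[(2E)-2-methyl-4-oxobut-2-en-1-yl]-2,2-di(propan-2-yl)-1,3-dioxa-2-silacyclooct-5-ene-8-carbaldehyde | O=C[C@H]1C/C(C)=C\[C@H](C/C(C)=C/C=O)O[Si](C(C)C)(C(C)C)O1
F12 | step 13 | 2α,8β-diacetoxy-13-chloro-11α-hydroxygermacra-1(10)Z,4E-dien-12,6α-olide | CC(=O)O[C@@H]1C/C(C)=C\[C@@H](OC(C)=O)C/C(C)=C/[C@H]2OC(=O)[C@](O)(CCl)[C@@H]21
A1 | alternative 1 | ten-membered 1(10)Z,4E-triene with a C2 tert-butyldimethylsilyl enol ether (ring carbons cis at C2=C3), O6-TBS, O8-TES and a C7 isopropenyl group | CC[Si](CC)(CC)O[C@@H]1C/C(C)=C\C(O[Si](C)(C)C(C)(C)C)=C/C(C)=C/[C@@H](O[Si](C)(C)C(C)(C)C)[C@@H]1C(C)=C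
A2 | alternative 2 | cyclopropane-fused γ-lactone (3-oxabicyclo[3.1.0]hexan-2-one) with an exo C8 triisopropylsilyloxy group and the C5–C1 side chain on C6 (O2-TBS) | O=C1O[C@H](/C=C(C)/C[C@H](O[Si](C)(C)C(C)(C)C)C=C)[C@H]2[C@H](O[Si](C(C)C)(C(C)C)C(C)C)[C@@H]12
A3 | alternative 3 | 2α-(tert-butyldimethylsilyloxy)-8β-hydroxy-13-norgermacra-1(10)Z,4E-dien-12,6α-olide | O[C@@H]1C/C(C)=C\[C@@H](O[Si](C)(C)C(C)(C)C)C/C(C)=C/[C@H]2OC(=O)C[C@@H]21
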